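The route rests on cutting the C11–C12 bond of the gem-dimethylcyclopentane (C3, C11, C12, C13, C14) that is fused to the homoadamantane triketone. C12, the ring carbon carrying both methyl groups, starts as the tertiary C–H of a 3-methylbutyl chain on C3. A rhodium carbenoid at C11, generated from a diazo group beside a temporary C10 ketone, inserts into that C–H bond; this closes the five-membered ring, creates the quaternary carbon and fixes the C11 stereocentre in one operation. The precursor is the complete cage (C1 benzoyl, C5 geranyl, C8 gem-dimethyl, C2/C4/C9 ketones) carrying the C10 ketone, the C11 diazo group and the untouched 3-methylbutyl group.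

Key step: step 18

Atom labels: C1 benzoyl bridgehead, C2 and C4 ketones flanking C3, C5 geranyl bridgehead, C6 CH2, C7 CH, C8 CMe2, C9 bridging ketone, C10–C11 the two-carbon bridge from C7 to C3, C12 ring CMe2, C13/C14 ring CH2 (C14 on C3). Geranyl = (2E)-3,7-dimethylocta-2,6-dien-1-yl; TIPS = triisopropylsilyl; TBS = tert-butyldimethylsilyl.

Assumption: the malonyl bridge of step 11 is taken to form anti to the C7 side chain (so compounds 20–26 are epimeric to the target at C7 until step 16 inverts that centre through the C10 enol), and O-methylation in step 12 is taken to favour the less hindered C2 oxygen.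

Remark: racemic compound 12 is listed with the SMILES of the enantiomer that is carried on.

Step 1
Reactants: 1 diethyl malonate; 2 1-bromo-3-methylbutane
Product: 3 diethyl 2-(3-methylbutyl)malonate
Conditions: NaOEt, EtOH, reflux (excess of 1)
Reagents that add atoms: none
Why: Malonic ester alkylation, in which the sodium enolate of 1 displaces the primary bromide of 2 by SN2 and the excess of 1 holds the reaction at mono-alkylation.

Step 2
Reactants: 3 diethyl 2-(3-methylbutyl)malonate
Product: 4 2-(3-methylbutyl)malonic acid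
Conditions: KOH, EtOH–H2O, reflux; then HCl (aq), 0 °C
Reagents that add atoms: potassium hydroxide (hydroxide oxygen), [K+].[OH-]
Why: Ester saponification followed by cold acidification frees the diacid, which does not decarboxylate at this temperature.

Step 3
Reactants: 4 2-(3-methylbutyl)malonic acid
Product: 5 2-(3-methylbutyl)malonyl dichloride
Conditions: (COCl)2, DMF (cat.), CH2Cl2, 0 °C → rt
Reagents that add atoms: oxalyl chloride, O=C(Cl)C(=O)Cl
Why: Acid chloride formation through the Vilsmeier-type chloroiminium ion converts both carboxyl groups under conditions mild enough to keep the monosubstituted malonyl chloride from losing HCl.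

Step 4
Reactants: 6 dimedone; 7 geranyl bromide
Product: 8 2-geranyl-5,5-dimethylcyclohexane-1,3-dione
Conditions: KOH (aq), H2O, rt → 50 °C
Reagents that add atoms: none
Why: C-alkylation of a cyclic 1,3-diketone enolate, in which water hydrogen-bonds the enolate oxygens so that the soft allylic bromide is attacked through C2 by SN2.

Step 5
Reactants: 8 2-geranyl-5,5-dimethylcyclohexane-1,3-dione
Product: 9 2-geranyl-3-methoxy-5,5-dimethylcyclohex-2-en-1-one
Conditions: TMSCHN2, MeOH–toluene, 0 °C → rt
Reagents that add atoms: (trimethylsilyl)diazomethane, C[Si](C)(C)C=[N+]=[N-]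
Why: O-methylation of the vinylogous acid by diazoalkane alkylation gives the single possible enol ether because 8 is symmetric.

Step 6
Reactants: 9 2-geranyl-3-methoxy-5,5-dimethylcyclohex-2-en-1-one; 10 chloroacetaldehyde
Product: 12 rac-(6S)-6-[(1R)-2-chloro-1-hydroxyethyl]-2-geranyl-3-methoxy-5,5-dimethylcyclohex-2-en-1-one (anti aldol; racemate), via lithium dienolate 11 (not isolated)
Conditions: LiN(i-Pr)2, THF, −78 °C; then anhydrous 10, −78 °C; AcOH quench at −78 °C
Reagents that add atoms: none
Why: Directed aldol addition, in which kinetic deprotonation at the α′ carbon gives the ring-locked E-enolate that should add to the aldehyde through a chair Zimmerman–Traxler transition state to give mainly the racemic anti adduct (the syn isomer is removed by chromatography), while the cold acidic quench prevents epoxide closure of the chlorohydrin.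

Step 7
Reactants: 12 rac-anti aldol adduct
Product: 13 (6S)-6-[(1R)-2-chloro-1-hydroxyethyl]-2-geranyl-3-methoxy-5,5-dimethylcyclohex-2-en-1-one (single enantiomer; recovered alcohol)
Conditions: Burkholderia cepacia lipase (immobilised), vinyl acetate, t-BuOMe, 30 °C, stopped near half conversion
Reagents that add atoms: none
Why: Lipase-catalysed kinetic resolution by enantioselective transesterification, in which the empirical size rule for secondary alcohols (bulky ring carbon against the small chloromethyl group) predicts acetylation of the (6R,1′S) enantiomer and recovery of the wanted (6S,1′R) alcohol, so that this step fixes the absolute configuration of the whole route.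

Step 8
Reactants: 13 (6S,1′R) chlorohydrin
Product: 14 (6S)-6-[(1R)-2-chloro-1-(triisopropylsilyloxy)ethyl]-2-geranyl-3-methoxy-5,5-dimethylcyclohex-2-en-1-one
Conditions: i-Pr3SiOTf, 2,6-lutidine, CH2Cl2, −78 → 0 °C
Reagents that add atoms: triisopropylsilyl triflate, CC(C)[Si](C(C)C)(C(C)C)OS(=O)(=O)C(F)(F)F
Why: Silyl ether formation with a silyl triflate and a hindered pyridine base protects the carbinol without retro-aldol or epoxide formation, and the TIPS group is chosen to survive the HCl set free in step 11.

Step 9
Reactants: 14 TIPS ether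
Product: 16 (4S)-4-[(1R)-2-chloro-1-(triisopropylsilyloxy)ethyl]-2-geranyl-5,5-dimethylcyclohex-2-en-1-one, via allylic alcohol 15 (not isolated)
Conditions: i-Bu2AlH, toluene, −78 °C; then 1 M HCl, THF, 0 °C → rt
Reagents that add atoms: water, O
Why: Stork–Danheiser 1,3-carbonyl transposition, in which 1,2-reduction of the vinylogous ester carbonyl and acid-promoted loss of water and methanol move the carbonyl to the former enol ether carbon and leave the stereocentre at C7 untouched.

Step 10
Reactants: 16 transposed enone
Product: 18 (4S)-1-(tert-butyldimethylsilyloxy)-4-[(1R)-2-chloro-1-(triisopropylsilyloxy)ethyl]-2-geranyl-5,5-dimethylcyclohex-1-ene, via lithium enolate 17 (not isolated)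
Conditions: LiBH(s-Bu)3, THF, −78 °C; then t-BuMe2SiCl, DMPU, −78 °C → rt
Reagents that add atoms: tert-butyldimethylsilyl chloride, CC(C)(C)[Si](C)(C)Cl
Why: Conjugate (1,4) hydride reduction of the β-unsubstituted enone by the bulky borohydride and O-silylation of the resulting enolate give the tetrasubstituted silyl enol ether regiospecifically.

Step 11
Reactants: 18 silyl enol ether; 5 2-(3-methylbutyl)malonyl dichloride
Product: 20 7-exo-[(1R)-2-chloro-1-(triisopropylsilyloxy)ethyl]-5-geranyl-2-hydroxy-8,8-dimethyl-3-(3-methylbutyl)bicyclo[3.3.1]non-2-ene-4,9-dione (enol tautomer shown; C1–H; C1 and C5 configured as in the target; C7 side chain anti to the C2–C4 bridge), via keto acid chloride 19 (not isolated)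
Conditions: 5 (excess), CH2Cl2, −20 °C → rt; then KOH (aq), BnEt3NCl, rt; HCl (aq) to pH 2
Reagents that add atoms: none
Why: Effenberger-type [3+3] annulation, in which the enol ether is C-acylated at C5 anti to the C7 side chain, the ketone then enolises towards C1 and is acylated by the second acid chloride on the same face, so that C5 and C1 are set by the C7 stereocentre, and the basic phase-transfer treatment converts any O-acylated enol lactone into the trione.

Step 12
Reactants: 20 bicyclic trione
Product: 21 7-exo-[(1R)-2-chloro-1-(triisopropylsilyloxy)ethyl]-5-geranyl-2-methoxy-8,8-dimethyl-3-(3-methylbutyl)bicyclo[3.3.1]non-2-ene-4,9-dione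
Conditions: TMSCHN2, MeOH–toluene, 0 °C
Reagents that add atoms: (trimethylsilyl)diazomethane, C[Si](C)(C)C=[N+]=[N-]
Why: O-methylation of the enolised 1,3-diketone by diazoalkane alkylation should occur mainly at the less hindered C2 oxygen and removes the acidic enol proton before the bridgehead metalation.

Step 13
Reactants: 21 methyl enol ether; 22 benzoyl chloride
Product: 24 1-benzoyl-7-exo-[(1R)-2-chloro-1-(triisopropylsilyloxy)ethyl]-5-geranyl-2-methoxy-8,8-dimethyl-3-(3-methylbutyl)bicyclo[3.3.1]non-2-ene-4,9-dione, via bridgehead lithium compound 23 (not isolated)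
Conditions: LiTMP (lithium 2,2,6,6-tetramethylpiperidide), THF, −78 °C; then 22, −78 → −40 °C
Reagents that add atoms: none
Why: Bridgehead lithiation–acylation, in which C1–H, flanked by the C9 ketone and the C2 enol ether carbon, is the only acidic hydrogen, and the resulting bridgehead carbanion is C-acylated with the only geometry the bicycle allows.

Step 14
Reactants: 24 C1-benzoyl silyl ether
Product: 25 1-benzoyl-7-exo-[(1R)-2-chloro-1-hydroxyethyl]-5-geranyl-2-methoxy-8,8-dimethyl-3-(3-methylbutyl)bicyclo[3.3.1]non-2-ene-4,9-dione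
Conditions: HF·pyridine, pyridine, THF, 0 °C → rt
Reagents that add atoms: none
Why: Fluoride-mediated desilylation under buffered acidic conditions frees the carbinol without an alkoxide that could close the chlorohydrin to an epoxide or attack the triketone.

Step 15
Reactants: 25 chlorohydrin
Product: 26 1-benzoyl-7-exo-(chloroacetyl)-5-geranyl-2-methoxy-8,8-dimethyl-3-(3-methylbutyl)bicyclo[3.3.1]non-2-ene-4,9-dione
Conditions: Dess–Martin periodinane, NaHCO3, CH2Cl2, 0 °C → rt
Reagents that add atoms: none
Why: Dess–Martin oxidation of the secondary alcohol gives the α-chloro ketone under buffered neutral conditions that spare the enol ether, the alkenes and the triketone.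

Step 16
Reactants: 26 chloroacetyl compound
Product: 28 caged tetraketone (homoadamantane with C10 ketone and C11 H2; C1 benzoyl; C3 3-methylbutyl; C5 geranyl; C7 now as in the target), via lithium diketonate 27 (not isolated)
Conditions: LiCl, DMF, 120 °C
Reagents that add atoms: none
Why: Halide-induced O-demethylation followed by intramolecular enolate C-alkylation, in which chloride removes the methyl group by SN2, the C10 ketone lets C7 equilibrate through its enol, and only the C7-endo epimer can bring C11 over C3, where displacement of chloride (seven-membered exo-tet closure) forms C3–C11, fixes C7 and sets the quaternary C3 with the only configuration the cage permits.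

Step 17
Reactants: 28 caged tetraketone
Product: 30 caged C11 diazo C10 ketone (key-step precursor), via trifluoroacetyl ketone 29 (not isolated)
Conditions: LiN(SiMe3)2, THF, −78 °C; CF3CO2CH2CF3, −78 °C; then MsN3, Et3N, H2O, MeCN, rt
Reagents that add atoms: methanesulfonyl azide, CS(=O)(=O)N=[N+]=[N-]
Why: Detrifluoroacetylative (Regitz-type) diazo transfer, in which the enolate at C11 (the only enolisable position) is trifluoroacetylated and the resulting 1,3-dicarbonyl compound takes N2 from the sulfonyl azide with loss of the trifluoroacetyl group, which avoids the alkoxide bases of a formylation route that would cleave the non-enolisable triketone.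

Step 18
Reactants: 30 caged C11 diazo C10 ketone
Product: 31 C10 ketone of the target (cyclopentane closed; C12 on the C2 side of C11)
Conditions: Rh2(S-PTTL)4 (dirhodium tetrakis[N-phthaloyl-(S)-tert-leucinate], 1 mol%), CH2Cl2, rt, slow addition of 30 at high dilution
Reagents that add atoms: none
Why: Loss of N2 from 30 at the dirhodium tetracarboxylate gives an electrophilic divalent-rhodium carbenoid at C11 that inserts into the tertiary C12–H bond of the 3-methylbutyl chain in a concerted, asynchronous three-centre step. The closest known reaction type is the dirhodium-catalysed intramolecular 1,5 C–H insertion of α-diazo ketones that gives cyclopentanes. The cyclopentane C3–C11–C12–C13–C14 is closed by forming C11–C12 through a five-membered transition state across the C3–C14–C13 tether. The new C11 stereocentre is set by the face of the carbenoid that C12 reaches; the wanted C2 face is screened by the axial C8 methyl, so control is sought from the chiral phthalimido carboxylate ligands, with the mirror-image catalyst tried alongside and the matched one used. Site selectivity is needed against the C13–H bonds (four-membered ring), the methyl C–H bonds on C12 (six-membered, primary), a methyl C–H on C8 that is also 1,5 to C11 through the carbonyl side (primary, much less reactive than tertiary) and the geranyl alkenes. The near geranyl alkene is kept away because the chain is equatorial on C5, trans across ring A to the axial C3–C11 bond, so cyclopropanation would need a trans bridge, and slow addition at high dilution suppresses intermolecular and macrocyclic reactions.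

Step 19
Reactants: 31 C10 ketone
Product: 32 C10 tosylhydrazone of 31
Conditions: TsNHNH2, PPTS (cat.), 4 Å molecular sieves, THF, 50 °C
Reagents that add atoms: p-toluenesulfonyl hydrazide, Cc1ccc(cc1)S(=O)(=O)NN
Why: Hydrazone condensation should occur at C10 because it is the only carbonyl flanked by CH groups, all others lying between quaternary carbons, and the weakly nucleophilic sulfonyl hydrazide under mild acid catalysis should not cause retro-Claisen cleavage.

Step 20
Reactants: 32 tosylhydrazone
Product: 34 CNP0168637.1 (target), via N-boryl hydrazide 33 (not isolated)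
Conditions: catecholborane, CHCl3, 0 °C → rt; then NaOAc·3H2O, 60 °C
Reagents that add atoms: none
Why: Tosylhydrazone reduction (Caglioti-type deoxygenation), in which catecholborane adds hydride to the C=N carbon and acetate-induced loss of sulfinate and N2 from the diazene leaves the C10 methylene without touching the hindered ketones, the alkenes or the C11 stereocentre.

Compound list
1 | diethyl malonate | CCOC(=O)CC(=O)OCC | starting material
2 | 1-bromo-3-methylbutane | CC(C)CCBr | starting material
3 | diethyl 2-(3-methylbutyl)malonate | CCOC(=O)C(CCC(C)C)C(=O)OCC | intermediate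
4 | 2-(3-methylbutyl)malonic acid | CC(C)CCC(C(=O)O)C(=O)O | intermediate
5 | 2-(3-methylbutyl)malonyl dichloride | CC(C)CCC(C(=O)Cl)C(=O)Cl | intermediate
6 | dimedone | CC1(C)CC(=O)CC(=O)C1 | starting material
7 | geranyl bromide | CC(C)=CCC/C(C)=C/CBr | starting material
8 | 2-geranyl-5,5-dimethylcyclohexane-1,3-dione | CC(C)=CCC/C(C)=C/CC1C(=O)CC(C)(C)CC1=O | intermediate
9 | 2-geranyl-3-methoxy-5,5-dimethylcyclohex-2-en-1-one | COC1=C(C/C=C(\C)CCC=C(C)C)C(=O)CC(C)(C)C1 | intermediate
10 | chloroacetaldehyde (anhydrous) | O=CCCl | starting material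
11 | lithium dienolate of 9 (deprotonated at ring carbon 6) | COC1=C(C/C=C(\C)CCC=C(C)C)C(O[Li])=CC(C)(C)C1 | intermediate
12 | rac-(6S)-6-[(1R)-2-chloro-1-hydroxyethyl]-2-geranyl-3-methoxy-5,5-dimethylcyclohex-2-en-1-one (anti aldol; racemate, enantiomer carried on is shown) | COC1=C(C/C=C(\C)CCC=C(C)C)C(=O)[C@H]([C@@H](O)CCl)C(C)(C)C1 | intermediate
13 | (6S)-6-[(1R)-2-chloro-1-hydroxyethyl]-2-geranyl-3-methoxy-5,5-dimethylcyclohex-2-en-1-one (single enantiomer) | COC1=C(C/C=C(\C)CCC=C(C)C)C(=O)[C@H]([C@@H](O)CCl)C(C)(C)C1 | intermediate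
14 | (6S)-6-[(1R)-2-chloro-1-(triisopropylsilyloxy)ethyl]-2-geranyl-3-methoxy-5,5-dimethylcyclohex-2-en-1-one | COC1=C(C/C=C(\C)CCC=C(C)C)C(=O)[C@H]([C@@H](O[Si](C(C)C)(C(C)C)C(C)C)CCl)C(C)(C)C1 | intermediate
15 | 6-[(1R)-2-chloro-1-(triisopropylsilyloxy)ethyl]-2-geranyl-3-methoxy-5,5-dimethylcyclohex-2-en-1-ol (ring carbon 6 as in 14; carbinol epimers) | COC1=C(C/C=C(\C)CCC=C(C)C)C(O)[C@H]([C@@H](O[Si](C(C)C)(C(C)C)C(C)C)CCl)C(C)(C)C1 | intermediate
16 | (4S)-4-[(1R)-2-chloro-1-(triisopropylsilyloxy)ethyl]-2-geranyl-5,5-dimethylcyclohex-2-en-1-one | O=C1CC(C)(C)[C@@H]([C@@H](O[Si](C(C)C)(C(C)C)C(C)C)CCl)C=C1C/C=C(\C)CCC=C(C)C | intermediate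
17 | lithium (4S)-4-[(1R)-2-chloro-1-(triisopropylsilyloxy)ethyl]-2-geranyl-5,5-dimethylcyclohex-1-en-1-olate | [Li]OC1=C(C/C=C(\C)CCC=C(C)C)C[C@H]([C@@H](O[Si](C(C)C)(C(C)C)C(C)C)CCl)C(C)(C)C1 | intermediate
18 | (4S)-1-(tert-butyldimethylsilyloxy)-4-[(1R)-2-chloro-1-(triisopropylsilyloxy)ethyl]-2-geranyl-5,5-dimethylcyclohex-1-ene | CC(C)(C)[Si](C)(C)OC1=C(C/C=C(\C)CCC=C(C)C)C[C@H]([C@@H](O[Si](C(C)C)(C(C)C)C(C)C)CCl)C(C)(C)C1 | intermediate
19 | keto acid chloride: cyclohexanone acylated at C5 (anti to the C7 side chain) by the 2-(3-methylbutyl)malonyl unit, second COCl free | CC(C)=CCC/C(C)=C/C[C@]1(C(=O)C(CCC(C)C)C(Cl)=O)C[C@H]([C@@H](O[Si](C(C)C)(C(C)C)C(C)C)CCl)C(C)(C)CC1=O | intermediate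
20 | 7-exo-[(1R)-2-chloro-1-(triisopropylsilyloxy)ethyl]-5-geranyl-2-hydroxy-8,8-dimethyl-3-(3-methylbutyl)bicyclo[3.3.1]non-2-ene-4,9-dione (C1–H; C1, C5 as in target; C7 epimeric to target) | CC(C)=CCC/C(C)=C/C[C@@]12C[C@H]([C@@H](O[Si](C(C)C)(C(C)C)C(C)C)CCl)C(C)(C)[C@H](C2=O)C(O)=C(CCC(C)C)C1=O | intermediate
21 | 2-O-methyl ether of 20 | CC(C)=CCC/C(C)=C/C[C@@]12C[C@H]([C@@H](O[Si](C(C)C)(C(C)C)C(C)C)CCl)C(C)(C)[C@H](C2=O)C(OC)=C(CCC(C)C)C1=O | intermediate
22 | benzoyl chloride | O=C(Cl)c1ccccc1 | starting material
23 | C1-lithio derivative of 21 | CC(C)=CCC/C(C)=C/C[C@@]12C[C@H]([C@@H](O[Si](C(C)C)(C(C)C)C(C)C)CCl)C(C)(C)[C@]([Li])(C2=O)C(OC)=C(CCC(C)C)C1=O | intermediate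
24 | 1-benzoyl derivative of 21 | CC(C)=CCC/C(C)=C/C[C@@]12C[C@H]([C@@H](O[Si](C(C)C)(C(C)C)C(C)C)CCl)C(C)(C)[C@](C(=O)c3ccccc3)(C2=O)C(OC)=C(CCC(C)C)C1=O | intermediate
25 | 1-benzoyl-7-exo-[(1R)-2-chloro-1-hydroxyethyl]-5-geranyl-2-methoxy-8,8-dimethyl-3-(3-methylbutyl)bicyclo[3.3.1]non-2-ene-4,9-dione | CC(C)=CCC/C(C)=C/C[C@@]12C[C@H]([C@@H](O)CCl)C(C)(C)[C@](C(=O)c3ccccc3)(C2=O)C(OC)=C(CCC(C)C)C1=O | intermediate
26 | 1-benzoyl-7-exo-(chloroacetyl)-5-geranyl-2-methoxy-8,8-dimethyl-3-(3-methylbutyl)bicyclo[3.3.1]non-2-ene-4,9-dione | CC(C)=CCC/C(C)=C/C[C@@]12C[C@H](C(=O)CCl)C(C)(C)[C@](C(=O)c3ccccc3)(C2=O)C(OC)=C(CCC(C)C)C1=O | intermediate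
27 | lithium diketonate of the O-demethylated C7-endo epimer of 26 | CC(C)=CCC/C(C)=C/C[C@@]12C[C@@H](C(=O)CCl)C(C)(C)[C@](C(=O)c3ccccc3)(C2=O)C(O[Li])=C(CCC(C)C)C1=O | intermediate
28 | caged tetraketone: homoadamantane with C2, C4, C9 and C10 ketones, C11 H2, C1 benzoyl, C3 3-methylbutyl, C5 geranyl, C8 gem-dimethyl | CC(C)=CCC/C(C)=C/C[C@@]12C[C@H]3C(=O)C[C@@](CCC(C)C)(C1=O)C(=O)[C@@](C(=O)c1ccccc1)(C2=O)C3(C)C | intermediate
29 | C11-trifluoroacetyl derivative of 28 (C11 epimers/enol) | CC(C)=CCC/C(C)=C/C[C@@]12C[C@H]3C(=O)C(C(=O)C(F)(F)F)[C@@](CCC(C)C)(C1=O)C(=O)[C@@](C(=O)c1ccccc1)(C2=O)C3(C)C | intermediate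
30 | caged C11 diazo C10 ketone with 3-methylbutyl on C3 (key-step precursor) | CC(C)=CCC/C(C)=C/C[C@@]12C[C@H]3C(=O)C(=[N+]=[N-])[C@@](CCC(C)C)(C1=O)C(=O)[C@@](C(=O)c1ccccc1)(C2=O)C3(C)C | intermediate
31 | C10 ketone of the target (gem-dimethylcyclopentane closed; C12 on the C2 side) | CC(C)=CCC/C(C)=C/C[C@@]12C[C@H]3C(=O)[C@@H]4C(C)(C)CC[C@]4(C1=O)C(=O)[C@@](C(=O)c1ccccc1)(C2=O)C3(C)C | intermediate
32 | C10 p-toluenesulfonylhydrazone of 31 | CC(C)=CCC/C(C)=C/C[C@@]12C[C@H]3C(=NNS(=O)(=O)c5ccc(C)cc5)[C@@H]4C(C)(C)CC[C@]4(C1=O)C(=O)[C@@](C(=O)c1ccccc1)(C2=O)C3(C)C | intermediate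
33 | N-(1,3,2-benzodioxaborol-2-yl)-N′-tosyl hydrazide at C10 (C10 epimers) | CC(C)=CCC/C(C)=C/C[C@@]12C[C@H]3C(N(NS(=O)(=O)c5ccc(C)cc5)B6Oc7ccccc7O6)[C@@H]4C(C)(C)CC[C@]4(C1=O)C(=O)[C@@](C(=O)c1ccccc1)(C2=O)C3(C)C | intermediate
34 | CNP0168637.1 | CC(C)=CCC/C(C)=C/C[C@@]12C[C@H]3C[C@@H]4C(C)(C)CC[C@]4(C1=O)C(=O)[C@@](C(=O)c1ccccc1)(C2=O)C3(C)C | target

Total step count: 20. Longest linear sequence: 17 steps (steps 4–20, from dimedone); the malonyl branch (steps 1–3) joins at step 11.

Steps most likely to fail

Step 18 (key step). The insertion may take the less hindered C4/C6 face of the carbenoid and give the wrong C11 configuration, or the carbenoid may be diverted to a methyl C–H of C8 or to an alkene. Fallback, from 30 back to 31: the stereocentre is set by protonation instead of by the catalyst. Insertion of 30 with the achiral, robust Rh2(esp)2 is run without regard to facial selectivity and should give mainly the C11-epimeric caged ketone F1. Because C11–H is the only enolisable hydrogen of F1, LiN(SiMe3)2 (THF, −78 °C) gives the C10–C11 enolate. Kinetic protonation with 2,6-di-tert-butylphenol from the C4/C6 face, which carries no axial methyl, swings C12 to the C2 side and returns the route at 31.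

Step 16 (cage closure). The enolate may be alkylated at oxygen, C3 may add to the C10 carbonyl with the alkoxide then closing an epoxide onto the chloromethyl group, or C7 may not invert fast enough. Fallback, from 26 back to 28: the ring is closed by aldol addition instead of alkylation. Kornblum oxidation of 26 (NaI, NaHCO3, DMSO, 60 °C) gives the α-keto aldehyde F2. LiCl in DMF at 120 °C then frees the diketone, whose C3 carbon adds to the aldehyde carbon C11 once C7 has epimerised, giving the caged C11 ketol F3. Acetylation (Ac2O, DMAP, pyridine) gives the caged C11 acetate F4, and reductive cleavage of the α-acetoxy ketone with zinc dust (Zn) in AcOH delivers 28.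

Step 13 (bridgehead benzoylation). The lithiated bridgehead, crowded by the neighbouring C8 quaternary carbon, may be acylated too slowly, so that the carbanion decomposes or the acid chloride is consumed by the amide base. Fallback, from 21 back to 24: acylation is replaced by aldol addition and oxidation. The bridgehead lithium compound 23 is trapped with benzaldehyde, a smaller and more reactive electrophile, to give the bridgehead carbinol F5 as a mixture of carbinol epimers. Dess–Martin oxidation (NaHCO3, CH2Cl2) converts both epimers into 24.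

Further compounds
F1 | step 18 | C11 epimer of the caged C10 ketone 31 (C12 on the C4 side) | CC(C)=CCC/C(C)=C/C[C@@]12C[C@H]3C(=O)[C@H]4C(C)(C)CC[C@]4(C1=O)C(=O)[C@@](C(=O)c1ccccc1)(C2=O)C3(C)C
F2 | step 16 | 1-benzoyl-5-geranyl-2-methoxy-8,8-dimethyl-3-(3-methylbutyl)-7-exo-(oxoacetyl)bicyclo[3.3.1]non-2-ene-4,9-dione (α-keto aldehyde) | CC(C)=CCC/C(C)=C/C[C@@]12C[C@H](C(=O)C=O)C(C)(C)[C@](C(=O)c3ccccc3)(C2=O)C(OC)=C(CCC(C)C)C1=O
F3 | step 16 | caged C11 ketol (28 with OH on C11; C11 epimers) | CC(C)=CCC/C(C)=C/C[C@@]12C[C@H]3C(=O)C(O)[C@@](CCC(C)C)(C1=O)C(=O)[C@@](C(=O)c1ccccc1)(C2=O)C3(C)C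
F4 | step 16 | caged C11 acetate (acetate of F3) | CC(C)=CCC/C(C)=C/C[C@@]12C[C@H]3C(=O)C(OC(C)=O)[C@@](CCC(C)C)(C1=O)C(=O)[C@@](C(=O)c1ccccc1)(C2=O)C3(C)C
F5 | step 13 | bridgehead carbinol: 21 with CH(OH)Ph on C1 (carbinol epimers) | CC(C)=CCC/C(C)=C/C[C@@]12C[C@H]([C@@H](O[Si](C(C)C)(C(C)C)C(C)C)CCl)C(C)(C)[C@](C(O)c3ccccc3)(C2=O)C(OC)=C(CCC(C)C)C1=O
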